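Slowness here lies in getting the partners into solution, not in their reaction. We want the end concentration of target across these flasks:

| flask | solid substrate | gas | time |
|---|---|---|---|
| eta | 6.0 mM | 5.2 mM (held) | 1.0 min |
| epsilon | 12 mM | 5.2 mM (held) | 1.0 min |
| beta | 25 mM | 5.2 mM (held) | 1.0 min |
| alpha | 50 mM | 5.2 mM (held) | 1.0 min |
| theta | 100 mM | 5.2 mM (held) | 1.0 min |

    solid substrate ⇌ dissolved substrate, rate k1*(cs1 - [dissolved substrate]) while solid is left; crystals form when [dissolved substrate] > cs1 (cs1 = 19 mM, k1 = 0.032 s⁻¹)
    dissolved substrate + reagent → target (k2 = 170 M⁻¹ s⁻¹)
    solid substrate + target → side product (k3 = 0.36 M⁻¹ s⁻¹)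
    gas ⇌ reagent, rate k4*(csat - [reagent]) (k4 = 0.11 s⁻¹, csat = 5.2 mM)

- percent here means solid substrate units held: one side product counts as two
- solid substrate is a solid; its amount is given per volume of the solution
- at the start none of reagent is dissolved
- at the start none of the solid substrate is in solution
- "hardly changes" means that all values lie within two and a half points (for a concentration: within two and a half percent of the largest)
- run time (eta): 1.0 min

- [target] at the end for eta, epsilon, beta, alpha, theta, in this order
- the shape of the row from first to last (falls, then rises / rises, then falls / rises all the way / hardly changes / falls all the way)

The reaction of dissolved substrate with reagent is fast against both feeds, as long as the partner stands at its limit. With c(dissolved substrate) at its solubility, reagent is consumed at 3.23 s⁻¹ against a transfer coefficient of 0.11 s⁻¹. With c(reagent) at saturation, dissolved substrate is consumed at 0.884 s⁻¹ against a dissolution coefficient of 0.032 s⁻¹.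

So we reckon the throughput of the run in two ways. From the gas side, with c(reagent) held at zero, transfer delivers 34.3 mM in the run; we call this the supply ceiling. From the solid side, with c(dissolved substrate) held at zero, dissolution delivers 36.5 mM. These come from different constants, yet they lie 0.0265 decades apart. Both cheat in the same way: each holds one partner at zero, while the reaction's rate is proportional to that partner. The throughput therefore stands below the smaller figure.

We set each charge against the ceiling in decades. Beside it stands the half-life of target under its pseudo-first-order loss to solid substrate, taken at the charged amount.

| flask | charge over ceiling, decades | half-life of target |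
|---|---|---|
| eta | −0.757 | 321 s |
| epsilon | −0.456 | 160 s |
| beta | −0.138 | 77.0 s |
| alpha | 0.163 | 38.5 s |
| theta | 0.464 | 19.3 s |

In eta the half-life is long against the run of 1.0 min, so we expect target to follow the charge. In theta it is shorter than the run, and balancing supply at the ceiling rate against that loss gives an estimate of 15.9 mM of target. The ceiling lies above the beta charge and below the alpha charge, so we expect a peak between those two flasks. Taking as estimates the charge in eta, the smaller of charge and ceiling in beta, 25.0 mM, and 15.9 mM in theta, the shape we commit to is rises, then falls.

The forecast gives 5.95 mM, 11.7 mM, 22 mM, 21 mM, 15 mM, with the shape rises, then falls. Its ground is that “With large charges the solid remains throughout and destroys target”. It caps target formation at roughly 27 mM in the run, where our ceiling stands at 34.3 mM.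

The simulation gives 5.98 mM, 11.8 mM, 22.7 mM, 21.5 mM, 14.6 mM, with the shape rises, then falls. The row turns at a reading of 31 mM of solid substrate, 91.6 % of the ceiling. Counting target made as target standing plus side product, one target per side product, alpha made 27.3 mM, or 79.5 % of the ceiling. Theta, with twice the charge of alpha, made 27.3 mM, or 79.5 % of the ceiling.

The constants used here were drawn at random within sensible limits; the rest is arithmetic.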